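**Plan**
1. Ring C is cut at O1–C2 (addition–elimination of a ring-A phenoxide on a 2-chlorobenzofuran-3-carboxylate) and at C4–C4a (Friedel–Crafts); ring D is cut at O7–CMe2 and C8–CH= (propargyl Claisen).
2. Ring A is then a fully substituted phloroglucinol with three different oxygens (O5: free OH beside the C6 prenyl group; O7: pyran oxygen; O8a: the pyranone O1) and hydrogens only on C8 and C4a; it is cut at C7–C8, C4a–C8a and C6–C7 into 3-ethoxy-4-prenylcyclobutenone and triisopropylsiloxyacetylene.
3. The ring-B block is cut at C3–C1′ and C2–O2′ (quinone plus enamino ester) and at its pyran ring (phenol plus prenal).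
4. Forward: ring A by benzannulation (step 5), ring D (steps 6–7); in parallel the B-ring pyran, quinone and furan ring (steps 8–12); then ring C through O1–C2 and C4–C4a (steps 13–15) and release of O5–H and O5′–H (step 16).
5. Stereochemistry: the target has no stereocentre; the only one met on the way, C4 of the racemic cyclobutenone, is erased when ring A aromatises.

Key step: step 5

Remark: the target SMILES holds no stereocentre and no stereogenic double bond, so the compound is achiral and only constitution needs control; atom labels follow flavonoid numbering (primes for ring B), and "6,7-(2,2-dimethyl-2H-pyrano)benzofuran" means a 2,2-dimethyl-2H-pyran fused to the benzofuran with its oxygen on C6 and its C4 (CH=) on C7.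

Step 1
Reactants: 1 5-methylhex-4-enoic acid
Product: 2 5-methylhex-4-enoyl chloride
Conditions: (COCl)2, DMF (cat.), CH2Cl2, 0 °C → rt
Reagents that add atoms: oxalyl chloride, ClC(=O)C(Cl)=O
Why: Acid chloride formation through the Vilsmeier-type chloroiminium catalyst is standard, and the trisubstituted alkene should tolerate the short exposure to HCl at 0 °C.

Step 2
Reactants: 2 5-methylhex-4-enoyl chloride; 3 ethoxyacetylene
Product: 5 (±)-3-ethoxy-4-(3-methylbut-2-en-1-yl)cyclobut-2-en-1-one, via ketene 4 (not isolated)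
Conditions: Et3N, 3 (3 equiv), Et2O/hexanes, 0 °C → rt
Reagents that add atoms: none
Why: Dehydrochlorination gives the aldoketene, which should be trapped by the excess ynol ether in a ketene–alkyne [2+2] cycloaddition (the established entry to 3-ethoxycyclobutenones), the nucleophilic alkyne CH bonding to the ketene carbonyl carbon; the new stereocentre is racemic and disappears in step 5.

Step 3
Reactants: 6 ethynyltrimethylsilane
Product: 9 1-(triisopropylsiloxy)-2-(trimethylsilyl)acetylene, via lithium (trimethylsilyl)acetylide 7 (not isolated), via lithium 2-(trimethylsilyl)ethynolate 8 (not isolated)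
Conditions: n-BuLi, THF, −78 °C; t-BuOOLi (from t-BuOOH + LiHMDS), −78 → 0 °C; TIPSOTf, −78 → 0 °C
Reagents that add atoms: tert-butyl hydroperoxide, CC(C)(C)OO; triisopropylsilyl trifluoromethanesulfonate, CC(C)[Si](OS(=O)(=O)C(F)(F)F)(C(C)C)C(C)C
Why: Oxidation of a lithium acetylide with lithium tert-butyl peroxide to the ynolate followed by O-silylation with a bulky silyl triflate is the usual route to triisopropylsiloxyalkynes; the C-silyl cap avoids handling monolithium acetylide, and the hindered electrophile should favour kinetic O- over C-silylation.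

Step 4
Reactants: 9 1-(triisopropylsiloxy)-2-(trimethylsilyl)acetylene
Product: 10 (triisopropylsiloxy)acetylene
Conditions: K2CO3 (cat.), MeOH, 0 °C, short contact; pentane extraction, distillation
Reagents that add atoms: none
Why: Base-catalysed methanolysis of an alkynyl–SiMe3 bond (protodesilylation) is fast at 0 °C, while the hindered O–Si(i-Pr)3 bond and the base-stable ynol ether are expected to survive short contact.

Step 5
Reactants: 5 (±)-3-ethoxy-4-(3-methylbut-2-en-1-yl)cyclobut-2-en-1-one; 10 (triisopropylsiloxy)acetylene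
Product: 15 3-ethoxy-2-(3-methylbut-2-en-1-yl)-5-(triisopropylsiloxy)phenol, via vinylketene 11 (not isolated), via vinylcyclobutenone 12 (not isolated), via dienylketene 13 (not isolated), via cyclohexadienone 14 (not isolated)
Conditions: 10 (1.3 equiv), toluene, 80 °C then 110 °C, sealed tube, Ar
Reagents that add atoms: none
Why: Heating opens 5 by conrotatory 4π electrocyclic cleavage to vinylketene 11 (the prenyl chain rotates outward, away from the ketene, so the pendant alkene cannot trap it), which adds [2+2] to ynol ether 10 with the nucleophilic alkyne CH (future C8) on the ketene carbonyl carbon (C7) and the siloxy carbon (C8a) on C4a; adduct 12 opens again to dienylketene 13, which closes and tautomerises to phenol 15. The closest known reaction type is the Danheiser benzannulation of cyclobutenones with alkoxy- and trialkylsiloxy-alkynes, which gives resorcinol monoethers. Ring A is closed by a thermal disrotatory 6π electrocyclisation of the dienylketene (C6–C7 bond), the two four-membered rings being transient. No stereocentre is created: the stereocentre of 5 and the sp3 carbon of 14 are erased on aromatisation. The step needs one regiochemistry in the [2+2] event, and the matched polarity of the ketene (electrophilic central carbon) and the ynol ether (nucleophilic β-carbon) should secure it, placing OSi(i-Pr)3 meta to the new OH with H on C8 and C4a. It also needs inward rotation of the alkenyl group when 12 opens; that opening is reversible, so the material should funnel through the cyclisable (3E)-dienylketene.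

Step 6
Reactants: 15 3-ethoxy-2-(3-methylbut-2-en-1-yl)-5-(triisopropylsiloxy)phenol; 16 3-chloro-3-methylbut-1-yne
Product: 17 [3-ethoxy-5-(2-methylbut-3-yn-2-yloxy)-4-(3-methylbut-2-en-1-yl)phenoxy]triisopropylsilane
Conditions: DBU, CuCl2·2H2O (cat.), MeCN, 0 °C
Reagents that add atoms: none
Why: Copper-catalysed O-propargylation of a phenol with a tertiary propargyl chloride proceeds at 0 °C even for ortho-substituted phenols and should leave the aryl silyl ether untouched.

Step 7
Reactants: 17 [3-ethoxy-5-(2-methylbut-3-yn-2-yloxy)-4-(3-methylbut-2-en-1-yl)phenoxy]triisopropylsilane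
Product: 20 7-ethoxy-2,2-dimethyl-8-(3-methylbut-2-en-1-yl)-5-(triisopropylsiloxy)-2H-chromene, via allenylphenol 18 (not isolated), via quinone methide 19 (not isolated)
Conditions: o-xylene, 140 °C
Reagents that add atoms: none
Why: The aromatic propargyl Claisen rearrangement ([3,3]) can deliver the allenyl group only to C8 because C6 carries the prenyl group; tautomerisation, 1,5-hydrogen shift and oxa-6π electrocyclisation then give the 2,2-dimethyl-2H-chromene (ring D).

Step 8
Reactants: 21 2,5-dimethoxyphenol; 22 3-methylbut-2-enal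
Product: 25 5,8-dimethoxy-2,2-dimethyl-2H-chromene, via dioxaborinine 23 (not isolated), via quinone methide 24 (not isolated)
Conditions: PhB(OH)2 (1 equiv), AcOH (cat.), toluene, reflux, Dean–Stark
Reagents that add atoms: none
Why: Phenylboronic acid-templated ortho-condensation of a phenol with an enal (benzodioxaborinine, fragmentation to the o-quinone methide, oxa-6π electrocyclisation) is a known chromene synthesis, and C6 is the only free ortho position of 21.

Step 9
Reactants: 25 5,8-dimethoxy-2,2-dimethyl-2H-chromene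
Product: 26 2,2-dimethyl-2H-chromene-5,8-dione
Conditions: (NH4)2Ce(NO3)6, MeCN/H2O, 0 °C
Reagents that add atoms: water, O
Why: Oxidative demethylation of a 1,4-dimethoxyarene with ceric ammonium nitrate gives the p-quinone within minutes at 0 °C and should outpace oxidation of the chromene double bond.

Step 10
Reactants: 26 2,2-dimethyl-2H-chromene-5,8-dione; 27 ethyl (2E)-3-(dimethylamino)prop-2-enoate
Product: 29 ethyl 5-hydroxy-6,7-(2,2-dimethyl-2H-pyrano)benzofuran-3-carboxylate, via hydroquinone adduct 28 (not isolated)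
Conditions: AcOH, rt
Reagents that add atoms: none
Why: In this Nenitzescu-type benzofuran synthesis the enamine β-carbon should add to quinone C6 (conjugate to the C8 carbonyl, the more electrophilic one because C5=O is a vinylogous ester of the pyran oxygen), after which the C5 hydroxyl closes onto the iminium carbon and dimethylamine is lost, leaving the free OH para to the furan oxygen and next to the pyran oxygen as ring B requires.

Step 11
Reactants: 29 ethyl 5-hydroxy-6,7-(2,2-dimethyl-2H-pyrano)benzofuran-3-carboxylate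
Product: 30 ethyl 5-(methoxymethoxy)-6,7-(2,2-dimethyl-2H-pyrano)benzofuran-3-carboxylate
Conditions: MOMCl, i-Pr2NEt, CH2Cl2, 0 °C → rt
Reagents that add atoms: chloromethyl methyl ether, COCCl
Why: O-Alkylation of the phenol to the MOM acetal masks the acidic OH for the lithiation and the addition–elimination steps.

Step 12
Reactants: 30 ethyl 5-(methoxymethoxy)-6,7-(2,2-dimethyl-2H-pyrano)benzofuran-3-carboxylate
Product: 32 ethyl 2-chloro-5-(methoxymethoxy)-6,7-(2,2-dimethyl-2H-pyrano)benzofuran-3-carboxylate, via 2-lithiobenzofuran 31 (not isolated)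
Conditions: LDA, THF, −78 °C; C2Cl6, −78 → −20 °C
Reagents that add atoms: hexachloroethane, ClC(Cl)(Cl)C(Cl)(Cl)Cl
Why: Directed deprotonation of a furan-3-carboxylate at C2 (next to the ester and α to the ring oxygen) followed by electrophilic chlorination is standard heteroaryl lithiation–halogenation.

Step 13
Reactants: 20 7-ethoxy-2,2-dimethyl-8-(3-methylbut-2-en-1-yl)-5-(triisopropylsiloxy)-2H-chromene; 32 ethyl 2-chloro-5-(methoxymethoxy)-6,7-(2,2-dimethyl-2H-pyrano)benzofuran-3-carboxylate
Product: 34 ethyl 2-{[7-ethoxy-2,2-dimethyl-8-(3-methylbut-2-en-1-yl)-2H-chromen-5-yl]oxy}-5-(methoxymethoxy)-6,7-(2,2-dimethyl-2H-pyrano)benzofuran-3-carboxylate, via caesium phenoxide 33 (not isolated)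
Conditions: CsF, DMF, 70 °C
Reagents that add atoms: none
Why: Fluoride cleaves the aryl silyl ether and the phenoxide formed in situ should displace chloride from C2 of 32 by addition–elimination (SNAr on a β-chloro-β-alkoxyacrylate), a known one-pot desilylation/O-arylation that forms the O1–C2 bond.

Step 14
Reactants: 34 ethyl 2-{[7-ethoxy-2,2-dimethyl-8-(3-methylbut-2-en-1-yl)-2H-chromen-5-yl]oxy}-5-(methoxymethoxy)-6,7-(2,2-dimethyl-2H-pyrano)benzofuran-3-carboxylate
Product: 35 2-{[7-ethoxy-2,2-dimethyl-8-(3-methylbut-2-en-1-yl)-2H-chromen-5-yl]oxy}-5-(methoxymethoxy)-6,7-(2,2-dimethyl-2H-pyrano)benzofuran-3-carboxylic acid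
Conditions: LiOH·H2O, THF/MeOH/H2O, 50 °C; then 1 M HCl to pH 4, 0 °C
Reagents that add atoms: lithium hydroxide, [Li+].[OH-]
Why: Saponification of the ester, as in the hydrolysis of 3-aryloxyacrylates on the way to chromones, should leave the O1–C2 bond intact because hydroxide attacks the ester carbonyl in preference to the donor-deactivated β-carbon.

Step 15
Reactants: 35 2-{[7-ethoxy-2,2-dimethyl-8-(3-methylbut-2-en-1-yl)-2H-chromen-5-yl]oxy}-5-(methoxymethoxy)-6,7-(2,2-dimethyl-2H-pyrano)benzofuran-3-carboxylic acid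
Product: 37 5-O-ethyl-5′-O-(methoxymethyl) ether of the target, via mixed anhydride 36 (not isolated)
Conditions: (CF3CO)2O, CH2Cl2, 0 °C → rt
Reagents that add atoms: none
Why: Intramolecular Friedel–Crafts acylation through the mixed trifluoroacetic anhydride closes the six-membered pyranone (C4–C4a) at the only free position of ring A, which three oxygens activate enough that no Lewis acid should be needed.

Step 16
Reactants: 37 5-O-ethyl-5′-O-(methoxymethyl) ether of the target
Product: 38 CNP0323631.0 (target)
Conditions: BCl3, CH2Cl2, −78 → 0 °C; aq. NaHCO3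
Reagents that add atoms: none
Why: Boron trichloride chelated between the C4 carbonyl and O5 should cleave the peri ethyl ether (chelation-assisted dealkylation of 5-alkoxychromones) and also the MOM acetal, without protic acid being present before work-up.

**Compound list**
1 | 5-methylhex-4-enoic acid | CC(C)=CCCC(=O)O | starting material
2 | 5-methylhex-4-enoyl chloride | CC(C)=CCCC(Cl)=O | intermediate
3 | ethoxyacetylene (ethoxyethyne) | CCOC#C | starting material
4 | (3-methylbut-2-en-1-yl)ketene, 5-methylhexa-1,4-dien-1-one (in situ) | CC(C)=CCC=C=O | intermediate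
5 | (±)-3-ethoxy-4-(3-methylbut-2-en-1-yl)cyclobut-2-en-1-one (racemate) | CCOC1=CC(=O)C1CC=C(C)C | intermediate
6 | ethynyltrimethylsilane | C#C[Si](C)(C)C | starting material
7 | lithium (trimethylsilyl)acetylide (in situ) | [Li]C#C[Si](C)(C)C | intermediate
8 | lithium 2-(trimethylsilyl)ethynolate (in situ) | [Li+].[O-]C#C[Si](C)(C)C | intermediate
9 | 1-(triisopropylsiloxy)-2-(trimethylsilyl)acetylene | C[Si](C)(C)C#CO[Si](C(C)C)(C(C)C)C(C)C | intermediate
10 | (triisopropylsiloxy)acetylene, ethynyloxytri(propan-2-yl)silane | C#CO[Si](C(C)C)(C(C)C)C(C)C | intermediate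
11 | (3Z)-3-ethoxy-7-methylocta-1,3,6-trien-1-one (vinylketene, in situ) | O=C=C/C(OCC)=C/CC=C(C)C | intermediate
12 | (±)-4-[(1Z)-1-ethoxy-5-methylhexa-1,4-dien-1-yl]-3-(triisopropylsiloxy)cyclobut-2-en-1-one (in situ) | O=C1C=C(O[Si](C(C)C)(C(C)C)C(C)C)C1/C(OCC)=C/CC=C(C)C | intermediate
13 | (3E,5Z)-5-ethoxy-9-methyl-3-(triisopropylsiloxy)deca-1,3,5,8-tetraen-1-one (dienylketene, in situ) | O=C=C/C(O[Si](C(C)C)(C(C)C)C(C)C)=C\C(OCC)=C\CC=C(C)C | intermediate
14 | (±)-5-ethoxy-6-(3-methylbut-2-en-1-yl)-3-(triisopropylsiloxy)cyclohexa-2,4-dien-1-one (in situ) | O=C1C=C(O[Si](C(C)C)(C(C)C)C(C)C)C=C(OCC)C1CC=C(C)C | intermediate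
15 | 3-ethoxy-2-(3-methylbut-2-en-1-yl)-5-(triisopropylsiloxy)phenol | CCOc1cc(O[Si](C(C)C)(C(C)C)C(C)C)cc(O)c1CC=C(C)C | intermediate
16 | 3-chloro-3-methylbut-1-yne | CC(C)(Cl)C#C | starting material
17 | [3-ethoxy-5-(2-methylbut-3-yn-2-yloxy)-4-(3-methylbut-2-en-1-yl)phenoxy]triisopropylsilane | CCOc1cc(O[Si](C(C)C)(C(C)C)C(C)C)cc(OC(C)(C)C#C)c1CC=C(C)C | intermediate
18 | 5-ethoxy-2-(3-methylbuta-1,2-dien-1-yl)-6-(3-methylbut-2-en-1-yl)-3-(triisopropylsiloxy)phenol (in situ) | CCOc1cc(O[Si](C(C)C)(C(C)C)C(C)C)c(C=C=C(C)C)c(O)c1CC=C(C)C | intermediate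
19 | (6Z)-3-ethoxy-2-(3-methylbut-2-en-1-yl)-6-(3-methylbut-2-en-1-ylidene)-5-(triisopropylsiloxy)cyclohexa-2,4-dien-1-one (in situ) | CC(C)=C/C=C1\C(=O)C(CC=C(C)C)=C(OCC)C=C1O[Si](C(C)C)(C(C)C)C(C)C | intermediate
20 | 7-ethoxy-2,2-dimethyl-8-(3-methylbut-2-en-1-yl)-5-(triisopropylsiloxy)-2H-chromene | CCOc1cc(O[Si](C(C)C)(C(C)C)C(C)C)c2C=CC(C)(C)Oc2c1CC=C(C)C | intermediate
21 | 2,5-dimethoxyphenol | COc1ccc(OC)c(O)c1 | starting material
22 | 3-methylbut-2-enal | CC(C)=CC=O | starting material
23 | (±)-5,8-dimethoxy-4-(2-methylprop-1-en-1-yl)-2-phenyl-4H-1,3,2-benzodioxaborinine (in situ) | COc1ccc(OC)c2OB(c3ccccc3)OC(C=C(C)C)c12 | intermediate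
24 | (6Z)-2,5-dimethoxy-6-(3-methylbut-2-en-1-ylidene)cyclohexa-2,4-dien-1-one (in situ) | CC(C)=C/C=C1\C(=O)C(OC)=CC=C1OC | intermediate
25 | 5,8-dimethoxy-2,2-dimethyl-2H-chromene | COc1ccc(OC)c2OC(C)(C)C=Cc12 | intermediate
26 | 2,2-dimethyl-2H-chromene-5,8-dione | CC1(C)C=CC2=C(O1)C(=O)C=CC2=O | intermediate
27 | ethyl (2E)-3-(dimethylamino)prop-2-enoate | CCOC(=O)/C=C/N(C)C | starting material
28 | ethyl 2-(5,8-dihydroxy-2,2-dimethyl-2H-chromen-6-yl)-3-(dimethylamino)prop-2-enoate (in situ; enamine geometry not fixed) | CCOC(=O)C(=CN(C)C)c1cc(O)c2OC(C)(C)C=Cc2c1O | intermediate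
29 | ethyl 5-hydroxy-6,7-(2,2-dimethyl-2H-pyrano)benzofuran-3-carboxylate (pyran O on C6, pyran CH= on C7) | CCOC(=O)c1coc2c3C=CC(C)(C)Oc3c(O)cc12 | intermediate
30 | ethyl 5-(methoxymethoxy)-6,7-(2,2-dimethyl-2H-pyrano)benzofuran-3-carboxylate | CCOC(=O)c1coc2c3C=CC(C)(C)Oc3c(OCOC)cc12 | intermediate
31 | ethyl 2-lithio-5-(methoxymethoxy)-6,7-(2,2-dimethyl-2H-pyrano)benzofuran-3-carboxylate (in situ) | CCOC(=O)c1c([Li])oc2c3C=CC(C)(C)Oc3c(OCOC)cc12 | intermediate
32 | ethyl 2-chloro-5-(methoxymethoxy)-6,7-(2,2-dimethyl-2H-pyrano)benzofuran-3-carboxylate | CCOC(=O)c1c(Cl)oc2c3C=CC(C)(C)Oc3c(OCOC)cc12 | intermediate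
33 | caesium 7-ethoxy-2,2-dimethyl-8-(3-methylbut-2-en-1-yl)-2H-chromen-5-olate (in situ) | CCOc1cc([O-])c2C=CC(C)(C)Oc2c1CC=C(C)C.[Cs+] | intermediate
34 | ethyl 2-{[7-ethoxy-2,2-dimethyl-8-(3-methylbut-2-en-1-yl)-2H-chromen-5-yl]oxy}-5-(methoxymethoxy)-6,7-(2,2-dimethyl-2H-pyrano)benzofuran-3-carboxylate | CCOC(=O)c1c(Oc2cc(OCC)c(CC=C(C)C)c3OC(C)(C)C=Cc23)oc2c3C=CC(C)(C)Oc3c(OCOC)cc12 | intermediate
35 | 2-{[7-ethoxy-2,2-dimethyl-8-(3-methylbut-2-en-1-yl)-2H-chromen-5-yl]oxy}-5-(methoxymethoxy)-6,7-(2,2-dimethyl-2H-pyrano)benzofuran-3-carboxylic acid | OC(=O)c1c(Oc2cc(OCC)c(CC=C(C)C)c3OC(C)(C)C=Cc23)oc2c3C=CC(C)(C)Oc3c(OCOC)cc12 | intermediate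
36 | mixed anhydride of 35 with trifluoroacetic acid (in situ) | FC(F)(F)C(=O)OC(=O)c1c(Oc2cc(OCC)c(CC=C(C)C)c3OC(C)(C)C=Cc23)oc2c3C=CC(C)(C)Oc3c(OCOC)cc12 | intermediate
37 | 5-O-ethyl-5′-O-(methoxymethyl) ether of the target | CC(C)=CCc1c2c(c3oc4oc5c6c(c(OCOC)cc5c4c(=O)c3c1OCC)OC(C)(C)C=C6)C=CC(C)(C)O2 | intermediate
38 | CNP0323631.0: benzofuro[2,3-b]chromen-4-one core with 5-OH, 6-(3-methylbut-2-en-1-yl), a 2,2-dimethyl-2H-pyran across O7/C8, a 2,2-dimethyl-2H-pyran across C3′/O4′ and 5′-OH | CC(C)=CCc1c2c(c3oc4oc5c6c(c(O)cc5c4c(=O)c3c1O)OC(C)(C)C=C6)C=CC(C)(C)O2 | target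

**Step count**
Total: 16 steps. Longest linear sequence: 9 steps (1 → 2 → 5 → 15 → 17 → 20 → 34 → 35 → 37 → 38); the branches from 6 and from 21 are also 9 steps long.

**Steps most likely to fail**

Step 3. Oxygen transfer from the peroxide to the weakly nucleophilic, silyl-capped acetylide may be slow, so that peroxide decomposition or attack at silicon competes and little ynolate 8 forms. The fallback makes the same ynolate by deprotonating a silylketene. It sets out from 3: lithiation with n-BuLi and quenching with Me3SiCl gives ethoxy(trimethylsilyl)acetylene F1. Heating F1 neat at about 120 °C expels ethene in a retro-ene reaction and gives (trimethylsilyl)ketene F2. Deprotonation of F2 with n-BuLi in THF at −100 °C gives 8, which is silylated with TIPSOTf as before; the route is rejoined at 9.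

Step 5. The 4π opening of the donor-stabilised 3-ethoxycyclobutenone may need temperatures at which the siloxyalkyne isomerises to the silylketene (1,3-silyl shift) or the vinylketene dimerises. The fallback generates vinylketene 11 at room temperature by 1,4-dehydrochlorination, so no cyclobutenone has to open first. It sets out from 2: acylation of Meldrum's acid (pyridine, CH2Cl2) and ethanolysis in hot ethanol give ethyl 7-methyl-3-oxooct-6-enoate F3. Triethyl orthoformate with catalytic acid in ethanol gives ethyl (2E)-3-ethoxy-7-methylocta-2,6-dienoate F4. Saponification with KOH gives potassium (2E)-3-ethoxy-7-methylocta-2,6-dienoate F5, which is kept as the salt to protect the enol ether. Oxalyl chloride converts it into (2E)-3-ethoxy-7-methylocta-2,6-dienoyl chloride F6. Triethylamine, added to F6 in the presence of 10, removes a γ-hydrogen and chloride to give 11, which adds to 10 to form 12; warming to about 80 °C then leads through 13 and 14. The route is rejoined at 15.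

Step 16. The Lewis acid may induce hydrochlorination of the prenyl or chromene alkenes, or cyclisation of the prenyl group onto the liberated O5–H, before the ethyl ether is fully cleaved. The fallback unmasks in two stages without boron halides. It sets out from 37: MgI2·OEt2 in toluene/Et2O at 60 °C chelates between the C4 carbonyl and O5, and iodide removes the ethyl group, giving the 5′-O-(methoxymethyl) ether of the target with free 5-OH F7. ZnBr2 with n-PrSH in CH2Cl2 at 0 °C then transfers the MOM group to the thiol; the route is rejoined at 38.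

Further compounds
F1 | step 3 | ethoxy(trimethylsilyl)acetylene | CCOC#C[Si](C)(C)C
F2 | step 3 | (trimethylsilyl)ketene | C[Si](C)(C)C=C=O
F3 | step 5 | ethyl 7-methyl-3-oxooct-6-enoate | CCOC(=O)CC(=O)CCC=C(C)C
F4 | step 5 | ethyl (2E)-3-ethoxy-7-methylocta-2,6-dienoate | CCO/C(CCC=C(C)C)=C/C(=O)OCC
F5 | step 5 | potassium (2E)-3-ethoxy-7-methylocta-2,6-dienoate | CCO/C(CCC=C(C)C)=C/C(=O)[O-].[K+]
F6 | step 5 | (2E)-3-ethoxy-7-methylocta-2,6-dienoyl chloride | CCO/C(CCC=C(C)C)=C/C(Cl)=O
F7 | step 16 | 5′-O-(methoxymethyl) ether of the target with free 5-OH | CC(C)=CCc1c2c(c3oc4oc5c6c(c(OCOC)cc5c4c(=O)c3c1O)OC(C)(C)C=C6)C=CC(C)(C)O2
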